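**Assumption:** Broussonol A has no stereocenter, so the "single enantiomer" is the one achiral compound; only regiochemistry and alkene geometry need control.

**Retrosynthetic overview**
1. Broussonol A (12) ⇒ its isomer, flavonol bis-ether 9 (7-O-prenyl, 4'-O-1,1-dimethylpropargyl). One thermal cascade moves both C5 units from O to C; pyran ring D closes last by oxa-6π electrocyclization of the ring B o-quinone methide, the closure presumed in the plant.
2. 9 ⇒ chalcone 7 by oxidative cyclization (chalcone → dihydroflavonol → flavonol, the biosynthetic order), which forms ring C.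
3. 7 ⇒ acetophenone 3 + aldehyde 6 (Claisen–Schmidt), run in the same pot as the oxidation and without protecting groups; the symmetry of 3 makes ring C closure unambiguous.
4. 3 ⇐ phloroacetophenone 1 + prenyl bromide 2; 6 ⇐ protocatechualdehyde 4 + 3-chloro-3-methylbut-1-yne 5.
5. Ring order: rings A and B are bought, ring C is formed in step 3, ring D in step 4.

**Route**

Step 1
Reactants: 1 2,4,6-trihydroxyacetophenone; 2 prenyl bromide
Product: 3 1-{2,6-dihydroxy-4-[(3-methylbut-2-en-1-yl)oxy]phenyl}ethan-1-one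
Conditions: K2CO3 (1.1 equiv), 2 (1.0 equiv), acetone, reflux, 6 h
Reagents that add atoms: none
Why: Williamson etherification; the 4-OH is the most acidic phenol and the only one not hydrogen-bonded to the acetyl group, so one equivalent of weak base in an aprotic solvent gives mainly the 4-O-prenyl ether rather than C-alkylation, and no stereocenter is formed.

Step 2
Reactants: 4 3,4-dihydroxybenzaldehyde; 5 3-chloro-3-methylbut-1-yne
Product: 6 3-hydroxy-4-[(2-methylbut-3-yn-2-yl)oxy]benzaldehyde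
Conditions: K2CO3 (1.1 equiv), KI (0.2 equiv), CuI (2 mol%), 5 (1.5 equiv), DMF, 60 °C
Reagents that add atoms: none
Why: Copper-assisted Williamson-type O-propargylation with the tertiary propargylic chloride; the 4-OH para to the formyl group is about four pKa units more acidic than the 3-OH, so one equivalent of base alkylates it selectively, and no stereocenter is formed.

Step 3
Reactants: 3 1-{2,6-dihydroxy-4-[(3-methylbut-2-en-1-yl)oxy]phenyl}ethan-1-one; 6 3-hydroxy-4-[(2-methylbut-3-yn-2-yl)oxy]benzaldehyde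
Product: 9 3,5-dihydroxy-2-{3-hydroxy-4-[(2-methylbut-3-yn-2-yl)oxy]phenyl}-7-[(3-methylbut-2-en-1-yl)oxy]-4H-chromen-4-one, via chalcone 7 (not isolated), via trans-dihydroflavonol 8 (not isolated)
Conditions: KOH (50% aq.), EtOH, Ar, rt, 48 h; then dilute (MeOH/H2O), 0 °C, 30% H2O2 (4 equiv), 0 °C → rt, 4 h; HCl to pH 3
Reagents that add atoms: hydrogen peroxide, OO
Why: Claisen–Schmidt condensation followed in the same pot by Algar–Flynn–Oyamada oxidation, in which phenoxide oxa-Michael closure of ring C, enolate hydroxylation by H2O2 to racemic trans-dihydroflavonol 8 and dehydrogenation (which erases both stereocenters) repeat the plant's chalcone → flavanone → dihydroflavonol → flavonol order; the two ortho-OH groups of 3 are symmetry-equivalent so only one flavonol can form, the second phenoxide should make the enone a poor acceptor for external HOO– (the aurone channel), and nucleophilic peroxide leaves the prenyl alkene and the alkyne untouched.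

Step 4
Reactants: 9 3,5-dihydroxy-2-{3-hydroxy-4-[(2-methylbut-3-yn-2-yl)oxy]phenyl}-7-[(3-methylbut-2-en-1-yl)oxy]-4H-chromen-4-one
Product: 12 Broussonol A, via o-quinone methide 10 (not isolated), via chromene prenyl ether 11 (not isolated)
Conditions: PhNEt2 (degassed), Ar, 140 °C, 2 h, then 195 °C, 1 h (sealed tube or microwave)
Reagents that add atoms: none
Why: Two thermal sigmatropic cascades on one substrate: aryl propargyl ether Claisen rearrangement to C5' and a 1,5-H shift give o-quinone methide 10 (the quinone methide tautomer of the 5'-prenyl o-quinone presumed in the plant), whose oxa-6π electrocyclization closes ring D to give 11, and at the higher temperature aromatic Claisen rearrangement of the 7-O-prenyl ether with allyl inversion puts the 1,1-dimethylallyl group on C8, expected to be favoured over C6 by bond fixation in the 5-hydroxychromone; the product is achiral, so no stereocenter is set.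

**Compound list**

1 | 2,4,6-trihydroxyacetophenone (phloroacetophenone) | CC(=O)c1c(O)cc(O)cc1O | starting material
2 | prenyl bromide (1-bromo-3-methylbut-2-ene) | CC(C)=CCBr | starting material
3 | 1-{2,6-dihydroxy-4-[(3-methylbut-2-en-1-yl)oxy]phenyl}ethan-1-one | CC(=O)c1c(O)cc(OCC=C(C)C)cc1O | intermediate
4 | 3,4-dihydroxybenzaldehyde (protocatechualdehyde) | O=Cc1ccc(O)c(O)c1 | starting material
5 | 3-chloro-3-methylbut-1-yne | C#CC(C)(C)Cl | starting material
6 | 3-hydroxy-4-[(2-methylbut-3-yn-2-yl)oxy]benzaldehyde | O=Cc1ccc(OC(C)(C)C#C)c(O)c1 | intermediate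
7 | chalcone, not isolated: (E)-1-{2,6-dihydroxy-4-[(3-methylbut-2-en-1-yl)oxy]phenyl}-3-{3-hydroxy-4-[(2-methylbut-3-yn-2-yl)oxy]phenyl}prop-2-en-1-one | O=C(/C=C/c1ccc(OC(C)(C)C#C)c(O)c1)c1c(O)cc(OCC=C(C)C)cc1O | intermediate
8 | trans-dihydroflavonol, not isolated, racemic, (2R,3R) enantiomer drawn: 3,5-dihydroxy-2-{3-hydroxy-4-[(2-methylbut-3-yn-2-yl)oxy]phenyl}-7-[(3-methylbut-2-en-1-yl)oxy]-2,3-dihydro-4H-chromen-4-one | O=C1[C@H](O)[C@@H](c2ccc(OC(C)(C)C#C)c(O)c2)Oc2cc(OCC=C(C)C)cc(O)c12 | intermediate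
9 | 3,5-dihydroxy-2-{3-hydroxy-4-[(2-methylbut-3-yn-2-yl)oxy]phenyl}-7-[(3-methylbut-2-en-1-yl)oxy]-4H-chromen-4-one | O=c1c(O)c(-c2ccc(OC(C)(C)C#C)c(O)c2)oc2cc(OCC=C(C)C)cc(O)c12 | intermediate
10 | o-quinone methide, not isolated: flavonol 9 in which ring B has become the (Z)-3'-hydroxy-5'-(3-methylbut-2-en-1-ylidene)-4'-oxocyclohexadienyl unit, 7-O-prenyl ether intact | O=c1c(O)c(C2=C/C(=C/C=C(C)C)C(=O)C(O)=C2)oc2cc(OCC=C(C)C)cc(O)c12 | intermediate
11 | chromene prenyl ether, not isolated: 3,5-dihydroxy-2-(8-hydroxy-2,2-dimethyl-2H-chromen-6-yl)-7-[(3-methylbut-2-en-1-yl)oxy]-4H-chromen-4-one | O=c1c(O)c(-c2cc(O)c3c(c2)C=CC(C)(C)O3)oc2cc(OCC=C(C)C)cc(O)c12 | intermediate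
12 | Broussonol A: 3,5,7-trihydroxy-2-(8-hydroxy-2,2-dimethyl-2H-chromen-6-yl)-8-(2-methylbut-3-en-2-yl)-4H-chromen-4-one | C=CC(C)(C)c1c(O)cc(O)c2c(=O)c(O)c(-c3cc(O)c4c(c3)C=CC(C)(C)O4)oc12 | target

**Totals**
Total step count: 4. Longest linear sequence: 3 steps (1 → 3 → 9 → 12, or 4 → 6 → 9 → 12).

**Steps most likely to fail**

Step 3 (one-pot condensation and oxidative cyclization without protecting groups). The polyanionic ketone enolizes slowly, 2',6'-dioxygenated chalcones are the classic substrates that divert to aurones, and the flavonol can over-oxidize. The fallback sets out from 3 and comes back at 9. MOMCl (1.1 equiv) and i-Pr2NEt in CH2Cl2 at 0 °C cap one of the two equivalent phenols to give 1-{2-hydroxy-6-(methoxymethoxy)-4-[(3-methylbut-2-en-1-yl)oxy]phenyl}ethan-1-one F1. Claisen–Schmidt condensation of F1 with 6 (KOH, EtOH, rt) gives the isolable chalcone (E)-1-{2-hydroxy-6-(methoxymethoxy)-4-[(3-methylbut-2-en-1-yl)oxy]phenyl}-3-{3-hydroxy-4-[(2-methylbut-3-yn-2-yl)oxy]phenyl}prop-2-en-1-one F2. Alkaline H2O2 at 0 °C on this 6'-O-MOM chalcone, a substrate class with precedent for flavonol formation, gives 3-hydroxy-2-{3-hydroxy-4-[(2-methylbut-3-yn-2-yl)oxy]phenyl}-5-(methoxymethoxy)-7-[(3-methylbut-2-en-1-yl)oxy]-4H-chromen-4-one F3. The chelated peri 5-O-MOM group is then removed with dilute HCl in MeOH/THF at rt, which gives 9.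

Step 4 (tandem rearrangement). The prenyl shift may give the C6 isomer alongside C8, and at 195 °C the new 7-OH can add to the 1,1-dimethylallyl group to form a dihydrofuran. The fallback sets out from 3 and 6 and comes back at 12; it fixes the regiochemistry before ring C exists.
- Heating 3 alone (PhNEt2, 190 °C, short time) can give only one Claisen product because 3 is symmetric: 1-[2,4,6-trihydroxy-3-(2-methylbut-3-en-2-yl)phenyl]ethan-1-one F4.
- MOMCl (2.2 equiv) and i-Pr2NEt should protect the 4-OH and the unhindered 6-OH and leave the phenol wedged between the acetyl and tert-alkyl groups free, giving 1-[2-hydroxy-4,6-bis(methoxymethoxy)-3-(2-methylbut-3-en-2-yl)phenyl]ethan-1-one F5.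
- Heating 6 alone (DMF, 140 °C) gives 8-hydroxy-2,2-dimethyl-2H-chromene-6-carbaldehyde F6.
- Claisen–Schmidt condensation of F5 with F6 (KOH, EtOH) gives the chalcone (E)-1-[2-hydroxy-4,6-bis(methoxymethoxy)-3-(2-methylbut-3-en-2-yl)phenyl]-3-(8-hydroxy-2,2-dimethyl-2H-chromen-6-yl)prop-2-en-1-one F7.
- Alkaline H2O2 at 0 °C closes ring C through the only free phenol, next to the tert-alkyl group, giving 3-hydroxy-2-(8-hydroxy-2,2-dimethyl-2H-chromen-6-yl)-5,7-bis(methoxymethoxy)-8-(2-methylbut-3-en-2-yl)-4H-chromen-4-one F8.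
- HCl in MeOH at 40 °C removes both MOM groups to give 12.

Step 1 (mono-O-prenylation of phloroacetophenone). The ambident phloroglucinol anion can C-prenylate or react twice. The fallback sets out from 1 and comes back at 3: Mitsunobu etherification with 3-methylbut-2-en-1-ol, PPh3 and DIAD in THF at 0 °C. It engages only the most acidic, non-chelated 4-OH under neutral conditions where no phenoxide is free to C-alkylate; it makes no new compound (entry F0).

**Further compounds**

F1 | step 3 | 1-{2-hydroxy-6-(methoxymethoxy)-4-[(3-methylbut-2-en-1-yl)oxy]phenyl}ethan-1-one | CC(=O)c1c(O)cc(OCC=C(C)C)cc1OCOC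
F2 | step 3 | (E)-1-{2-hydroxy-6-(methoxymethoxy)-4-[(3-methylbut-2-en-1-yl)oxy]phenyl}-3-{3-hydroxy-4-[(2-methylbut-3-yn-2-yl)oxy]phenyl}prop-2-en-1-one | O=C(/C=C/c1ccc(OC(C)(C)C#C)c(O)c1)c1c(O)cc(OCC=C(C)C)cc1OCOC
F3 | step 3 | 3-hydroxy-2-{3-hydroxy-4-[(2-methylbut-3-yn-2-yl)oxy]phenyl}-5-(methoxymethoxy)-7-[(3-methylbut-2-en-1-yl)oxy]-4H-chromen-4-one | O=c1c(O)c(-c2ccc(OC(C)(C)C#C)c(O)c2)oc2cc(OCC=C(C)C)cc(OCOC)c12
F4 | step 4 | 1-[2,4,6-trihydroxy-3-(2-methylbut-3-en-2-yl)phenyl]ethan-1-one | CC(=O)c1c(O)cc(O)c(C(C)(C)C=C)c1O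
F5 | step 4 | 1-[2-hydroxy-4,6-bis(methoxymethoxy)-3-(2-methylbut-3-en-2-yl)phenyl]ethan-1-one | CC(=O)c1c(OCOC)cc(OCOC)c(C(C)(C)C=C)c1O
F6 | step 4 | 8-hydroxy-2,2-dimethyl-2H-chromene-6-carbaldehyde | O=Cc1cc(O)c2c(c1)C=CC(C)(C)O2
F7 | step 4 | (E)-1-[2-hydroxy-4,6-bis(methoxymethoxy)-3-(2-methylbut-3-en-2-yl)phenyl]-3-(8-hydroxy-2,2-dimethyl-2H-chromen-6-yl)prop-2-en-1-one | O=C(/C=C/c1cc(O)c2c(c1)C=CC(C)(C)O2)c1c(OCOC)cc(OCOC)c(C(C)(C)C=C)c1O
F8 | step 4 | 3-hydroxy-2-(8-hydroxy-2,2-dimethyl-2H-chromen-6-yl)-5,7-bis(methoxymethoxy)-8-(2-methylbut-3-en-2-yl)-4H-chromen-4-one | C=CC(C)(C)c1c(OCOC)cc(OCOC)c2c(=O)c(O)c(-c3cc(O)c4c(c3)C=CC(C)(C)O4)oc12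
F0 | step 1 | none | none
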